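## Retrosynthetic overview

- Numbering is that of ent-kaurane: ring A = C1–C5, C10 (C18 methyl and C19 acid on C4, C20 methyl on C10); C6 acid on C5; C7 aldehyde on C8; ring C = C8, C9, C11–C14; ring D = C8, C14, C13, C16, C15; C17 methylene.
- Enabling feature: C6 and C7 are the two ends of a cut C6–C7 bond. With that bond restored as a temporary cyclohexanone ring B (C5, C6, C7, C8, C9, C10), the C6 and C12 carbonyls are 1,6-related across C7–C8–C9–C11 (hydrodimer of an enone and an enal), and C12–C13–C16=C17 is a carbonyl-ene retron.
- Key disconnections: C8–C9 (reductive β,β′-coupling, closes ring B) together with C12–C13 (carbonyl-ene, closes ring C) in one flask from monocyclic 18; then C6–C7 (periodate scission of an α-ketol) and C8–C15 (enamine/π-allyl alkylation, ring D).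
- Ring A (C4, C5, C10) comes from a Diels–Alder reaction of 3-methyl-2-pyrone with citraconic anhydride and is resolved once; C10 then relays to C9, C9 to C13, and C13 to C8.
- Ring order: A, then B and C together, B opened again, D last.

Key step: step 11

Remark: racemic compounds 4–9 are drawn as the enantiomer that is carried on after the resolution in step 6; the absolute configuration enters only there.

## Route

Step 1
Reactants: 1 3-bromo-2H-pyran-2-one
Product: 2 3-methyl-2H-pyran-2-one
Conditions: MeZnCl (1.3 equiv), Pd(PPh3)4 (5 mol %), THF, 50 °C
Reagents that add atoms: methylzinc chloride, C[Zn]Cl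
Why: Negishi cross-coupling at the C–Br bond next to the lactone carbonyl (oxidative addition to zerovalent palladium, transmetalation, reductive elimination) should install the methyl group that becomes C20; no stereocentre is formed.

Step 2
Reactants: 2 3-methyl-2H-pyran-2-one; 3 citraconic anhydride
Product: 4 racemic endo cycloadduct
Conditions: toluene, 100 °C, sealed tube
Reagents that add atoms: none
Why: Normal-demand Diels–Alder reaction of the cisoid pyrone diene with the cyclic dienophile, in which the nucleophilic C3 terminus of the pyrone (future C10) should bond to the unsubstituted anhydride carbon (future C5), keeping the two methyl-bearing carbons apart, and the endo (Alder) mode places the anhydride syn to the new C=C bridge and anti to the lactone bridge, so that C20, C19 and C6 end on one face of the future ring A and C9 on the other.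

Step 3
Reactants: 4 racemic endo cycloadduct
Product: 6 racemic cyclohexene acid anhydride, via tributylstannyl ester 5 (not isolated)
Conditions: Pd(PPh3)4 (5 mol %), Bu3SnH (1.3 equiv), THF, 25 °C; then 1 M HCl
Reagents that add atoms: none
Why: Zerovalent palladium should ionise the strained bridgehead allylic C–O bond of the lactone to a cyclohexenyl π-allyl complex carrying the C9 carboxylate, and hydride transfer from Bu3SnH (hydrostannolytic cleavage of an allylic ester) gives the cyclohexene acid; the alkene position is of no consequence and no stereocentre is touched.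

Step 4
Reactants: 6 racemic cyclohexene acid anhydride
Product: 7 racemic cyclohexane acid anhydride
Conditions: H2 (1 atm), 10 % Pd/C, EtOAc, 25 °C
Reagents that add atoms: none
Why: Heterogeneous hydrogenation of the cis-disubstituted ring alkene should be fast and leaves acid and anhydride alone; C1 and C2 become methylene groups, so no stereocentre is formed.

Step 5
Reactants: 7 racemic cyclohexane acid anhydride
Product: 9 racemic lactone acid, via hydroxymethyl anhydride 8 (not isolated)
Conditions: BH3·SMe2 (1.2 equiv), THF, 0 to 25 °C; MeOH; then DMAP (cat.), CH2Cl2, 25 °C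
Reagents that add atoms: none
Why: Borane reduces a free carboxylic acid much faster than an anhydride, and the neopentyl alcohol 8 should then open the anhydride at the only carbonyl it can reach through a five-membered ring (C6), giving the trans-fused γ-lactone and freeing the C19 acid without change at any stereocentre.

Step 6
Reactants: 9 racemic lactone acid
Product: 10 lactone acid, single enantiomer
Conditions: 1-phenylethylamine (0.5–1.0 equiv; amine enantiomer chosen to precipitate the salt of 10), EtOAc/2-propanol, fractional crystallisation; then 1 M HCl
Reagents that add atoms: none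
Why: Classical resolution through diastereomeric ammonium salts; the salt of the enantiomer with the ring A configuration of the target is collected and acidified, the absolute configuration to be confirmed crystallographically.

Step 7
Reactants: 11 5-bromopent-1-ene; 12 2-methylbut-2-ene
Product: 13 6-bromo-2-methylhex-2-ene
Conditions: second-generation Grubbs catalyst (2 mol %), 12 as co-solvent, CH2Cl2, 40 °C
Reagents that add atoms: none
Why: Olefin cross-metathesis of a terminal alkene with a trisubstituted isopropylidene donor should give the prenyl-type alkene with loss of propene; the alkyl bromide is inert.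

Step 8
Reactants: 10 lactone acid, single enantiomer; 13 6-bromo-2-methylhex-2-ene
Product: 15 hydroxy keto acid, via 5-methylhex-4-enyllithium 14 (not isolated)
Conditions: 13 (2.3 equiv), t-BuLi (4.6 equiv), Et2O, −78 °C; then 10, THF, −78 to −40 °C; aq. NH4Cl
Reagents that add atoms: none
Why: Bromine–lithium exchange gives the primary alkyllithium, the first equivalent of which deprotonates the acid while the second adds once to the lactone carbonyl (nucleophilic acyl substitution arrested at the lithium hemiketal at −78 °C, carboxylate inert), so the ketone appears only on work-up and no stereocentre changes.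

Step 9
Reactants: 15 hydroxy keto acid
Product: 16 aldehyde enone acid
Conditions: IBX (3.5 equiv), DMSO, 70 °C
Reagents that add atoms: none
Why: IBX should oxidise the primary alcohol (through the open hydroxy ketone form) to the aldehyde, which has no α-hydrogen and stops there, and dehydrogenate the ketone (IBX-mediated α,β-dehydrogenation) toward C7–C8, the only side with a β-hydrogen because C4 and C10 are quaternary, giving the E-enone.

Step 10
Reactants: 16 aldehyde enone acid; 17 (triphenylphosphoranylidene)acetaldehyde
Product: 18 enal enone acid
Conditions: toluene, 90 °C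
Reagents that add atoms: none
Why: Wittig olefination with the stabilised formylmethylene ylide is E-selective and should react at the aldehyde only, since the enone ketone is inert to this ylide.

Step 11
Reactants: 18 enal enone acid
Product: 20 tricyclic hydroxy keto acid, via keto aldehyde 19 (not isolated)
Conditions: SmI2 (2.1 equiv, slow addition), t-BuOH (2 equiv), THF (0.005 M), −78 °C; then, in the same flask, solvent exchange to CH2Cl2, Me2AlCl (6 equiv), −78 to −20 °C; aq. potassium sodium tartrate
Reagents that add atoms: none
Why: Proposed new method: divalent samarium reduces the enal to a samarium allyl ketyl whose C9 end adds to C8 of the enone, and a second electron turns the C7 radical into an enolate, so two electrophilic β-carbons are joined by polarity reversal; protonation by t-BuOH releases keto aldehyde 19, which Me2AlCl closes by an intramolecular carbonyl-ene reaction (C12=O as enophile, C13=C16 as ene, hydrogen from a prenyl methyl). The closest known reaction types are the SmI2- or cathode-mediated reductive cyclisation (hydrodimerisation) of tethered bis-enones and bis-enoates and the Lewis-acid carbonyl-ene cyclisation of citronellal to isopulegol; new are the enal–enone pair with the enone carbonyl inside the forming ring and the telescoping of the two events. Ring B closes 6-endo-trig at the enone (6-exo with respect to the enal), and ring C closes through a six-membered chair ene transition state. C9 is controlled by C10 (chair with the C11 chain equatorial, H9 axial and anti to the axial C20 methyl); C8 by the E-enone geometry (C14 chain equatorial, trans to C11; temporary); C13 by C9 and C8 through the trans-fused chair in which the new isopropenyl group is equatorial, hence trans across ring C to C10 as in the target; the equatorial C12 hydroxyl is erased later by oxidation. The step needs coupling to outrun plain conjugate reduction and pinacol coupling, which high dilution, slow addition of just two electron equivalents and the six-membered chair should secure, and it needs the ene reaction to choose the aldehyde over the C6 ketone, which the much higher reactivity of Lewis-acid-bound aldehydes and the six-membered geometry should secure.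

Step 12
Reactants: 20 tricyclic hydroxy keto acid
Product: 21 α-hydroxy ketone
Conditions: KN(SiMe3)2 (3.3 equiv), THF, −78 °C; then 2-(phenylsulfonyl)-3-phenyloxaziridine (1.5 equiv); aq. NH4Cl
Reagents that add atoms: 2-(phenylsulfonyl)-3-phenyloxaziridine, O=S(=O)(c1ccccc1)N1OC1c1ccccc1
Why: Enolate oxidation with an N-sulfonyloxaziridine: after deprotonation of the acid and the alcohol, the base should enolise the C6 ketone toward C7 only (C5–H is shielded by two quaternary neighbours) and the enolate takes up oxygen at C7, whose configuration is irrelevant because this carbon becomes the aldehyde.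

Step 13
Reactants: 21 α-hydroxy ketone
Product: 22 allylic chloride
Conditions: N-chlorosuccinimide (1.1 equiv), PhSeCl (10 mol %), CH2Cl2, 25 °C
Reagents that add atoms: N-chlorosuccinimide, O=C1CCC(=O)N1Cl
Why: Selenium-catalysed ene-type allylic chlorination: the electrophile should add to the terminal carbon of the 1,1-disubstituted alkene and the adduct collapses with loss of a methyl hydrogen, giving the 2-(chloromethyl)allyl group with a regenerated exocyclic methylene, while alcohols, ketone and acid are tolerated.

Step 14
Reactants: 22 allylic chloride
Product: 23 seco hydroxy aldehyde diacid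
Conditions: NaIO4 (3 equiv), THF/H2O 2:1, 25 °C
Reagents that add atoms: water, O
Why: Periodate cleavage of the α-hydroxy ketone (Malaprade-type oxidation through the ketone hydrate) should cut the C6–C7 bond of temporary ring B, turning the ketone carbon C6 into the carboxylic acid and the carbinol carbon C7 into the aldehyde, with alkene and allylic chloride inert.

Step 15
Reactants: 23 seco hydroxy aldehyde diacid
Product: 24 seco keto aldehyde diacid
Conditions: Dess–Martin periodinane (1.3 equiv), CH2Cl2, 0 to 25 °C
Reagents that add atoms: none
Why: Dess–Martin oxidation should convert the secondary C12 alcohol into the ketone without touching the aldehyde or the acids; C8 and C13 are now epimerisable but both prefer the equatorial arrangement drawn, and C8 is reset in the next step.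

Step 16
Reactants: 24 seco keto aldehyde diacid
Product: 26 CNP0320711.1, via pyrrolidine enamine 25 (not isolated)
Conditions: Pd(PPh3)4 (5 mol %), pyrrolidine (30 mol %), Et3N (3.5 equiv), THF/DMSO, 25 to 40 °C; then aq. citric acid
Reagents that add atoms: none
Why: Intramolecular Tsuji–Trost α-allylation of an aldehyde under dual enamine/palladium catalysis: zerovalent palladium ionises the allylic chloride to a 2-substituted π-allyl complex, the enamine attacks one of its two equivalent termini through C8 (five-membered ring, quaternary centre) and hydrolysis returns the aldehyde; C8 is set because the allyl unit is anchored on C13 and can reach only the face that gives the bicyclo[3.2.1]octane, and the exocyclic methylene is kept.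

## Compound list

1 | 3-bromo-2H-pyran-2-one | BrC1=CC=COC1=O | starting material
2 | 3-methyl-2H-pyran-2-one | CC1=CC=COC1=O | intermediate
3 | citraconic anhydride (3-methylfuran-2,5-dione) | CC1=CC(=O)OC1=O | starting material
4 | racemic 4,7-dimethyl-3-oxo-2-oxabicyclo[2.2.2]oct-5-ene-7,8-dicarboxylic anhydride, endo (anhydride syn to C5=C6, 7-methyl syn to the lactone bridge) | C[C@]12C=C[C@H](OC1=O)[C@@](C)(C(=O)OC3=O)[C@H]23 | intermediate
5 | tributylstannyl ester of acid 6 | CCCC[Sn](CCCC)(CCCC)OC(=O)[C@]1(C)C=CC[C@@]2(C)C(=O)OC(=O)[C@@H]12 | intermediate (not isolated)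
6 | racemic 1,3-dimethylcyclohex-4-ene-1,2,3-tricarboxylic acid 1,2-anhydride (cis-fused anhydride; free 3-carboxyl trans to it, 3-methyl cis to it) | OC(=O)[C@]1(C)C=CC[C@@]2(C)C(=O)OC(=O)[C@@H]12 | intermediate
7 | racemic 1,3-dimethylcyclohexane-1,2,3-tricarboxylic acid 1,2-anhydride (same relative configuration) | OC(=O)[C@]1(C)CCC[C@@]2(C)C(=O)OC(=O)[C@@H]12 | intermediate
8 | racemic 3-(hydroxymethyl)-1,3-dimethylcyclohexane-1,2-dicarboxylic anhydride | OC[C@]1(C)CCC[C@@]2(C)C(=O)OC(=O)[C@@H]12 | intermediate (not isolated)
9 | racemic 3a,7-dimethyl-1-oxooctahydro-2-benzofuran-7-carboxylic acid (trans-fused γ-lactone, carboxyl cis to the angular methyl) | C[C@@]12CCC[C@@](C)(C(=O)O)[C@H]1C(=O)OC2 | intermediate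
10 | the same lactone acid as the single enantiomer with the ring A configuration of the target | C[C@@]12CCC[C@@](C)(C(=O)O)[C@H]1C(=O)OC2 | intermediate
11 | 5-bromopent-1-ene | C=CCCCBr | starting material
12 | 2-methylbut-2-ene | CC=C(C)C | starting material
13 | 6-bromo-2-methylhex-2-ene | CC(C)=CCCCBr | intermediate
14 | 5-methylhex-4-enyllithium | [Li]CCCC=C(C)C | intermediate (not isolated)
15 | 3-(hydroxymethyl)-1,3-dimethyl-2-(6-methylhept-5-enoyl)cyclohexane-1-carboxylic acid (carboxyl, acyl and 3-methyl on one face; in equilibrium with its cyclic hemiketal) | OC[C@]1(C)CCC[C@@](C)(C(=O)O)[C@H]1C(=O)CCCC=C(C)C | intermediate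
16 | 3-formyl-1,3-dimethyl-2-[(2E)-6-methylhepta-2,5-dienoyl]cyclohexane-1-carboxylic acid | O=C[C@]1(C)CCC[C@@](C)(C(=O)O)[C@H]1C(=O)/C=C/CC=C(C)C | intermediate
17 | (triphenylphosphoranylidene)acetaldehyde | O=CC=P(c1ccccc1)(c1ccccc1)c1ccccc1 | starting material
18 | 1,3-dimethyl-2-[(2E)-6-methylhepta-2,5-dienoyl]-3-[(1E)-3-oxoprop-1-en-1-yl]cyclohexane-1-carboxylic acid | O=C/C=C/[C@]1(C)CCC[C@@](C)(C(=O)O)[C@H]1C(=O)/C=C/CC=C(C)C | intermediate
19 | 1,4a-dimethyl-6-(3-methylbut-2-en-1-yl)-8-oxo-5-(2-oxoethyl)decahydronaphthalene-1-carboxylic acid (trans ring fusion; 5- and 6-substituents trans-diequatorial) | O=CC[C@@H]1[C@@H](CC=C(C)C)CC(=O)[C@H]2[C@@]1(C)CCC[C@@]2(C)C(=O)O | intermediate (not isolated)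
20 | tricyclic hydroxy keto acid, rings A, B, C trans-anti-trans: C6 ketone, equatorial C12 hydroxyl, equatorial C13 isopropenyl, C19 acid (8,15-seco-ent-kaurane skeleton) | C=C(C)[C@H]1C[C@H]2CC(=O)[C@H]3[C@@](C)(CCC[C@@]3(C)C(=O)O)[C@@H]2C[C@@H]1O | intermediate
21 | 7-hydroxy derivative of 20 (C7 epimers, both usable) | C=C(C)[C@H]1C[C@H]2C(O)C(=O)[C@H]3[C@@](C)(CCC[C@@]3(C)C(=O)O)[C@@H]2C[C@@H]1O | intermediate
22 | 21 with the C13 substituent changed to 3-chloroprop-1-en-2-yl | C=C(CCl)[C@H]1C[C@H]2C(O)C(=O)[C@H]3[C@@](C)(CCC[C@@]3(C)C(=O)O)[C@@H]2C[C@@H]1O | intermediate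
23 | ring-B-opened diacid: cyclohexane ring C carrying CHO (C8), ring A (C9), OH (C12) and 3-chloroprop-1-en-2-yl (C13), all equatorial; C6 and C19 acids on ring A | C=C(CCl)[C@H]1C[C@@H](C=O)[C@@H](C[C@@H]1O)[C@]1(C)CCC[C@@](C)(C(=O)O)[C@H]1C(=O)O | intermediate
24 | 12-oxo analogue of 23 | C=C(CCl)[C@H]1C[C@@H](C=O)[C@@H](CC1=O)[C@]1(C)CCC[C@@](C)(C(=O)O)[C@H]1C(=O)O | intermediate
25 | pyrrolidine enamine of 24 | C=C(CCl)[C@H]1CC(=CN2CCCC2)[C@@H](CC1=O)[C@]1(C)CCC[C@@](C)(C(=O)O)[C@H]1C(=O)O | intermediate (not isolated)
26 | CNP0320711.1 (7,12-dioxo-6,7-seco-ent-kaur-16-ene-6,19-dioic acid) | C=C1C[C@]2(C=O)C[C@H]1C(=O)C[C@H]2[C@]1(C)CCC[C@@](C)(C(=O)O)[C@H]1C(=O)O | target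

## Step count and risks

Total step count: 16. Longest linear sequence: 15 steps (steps 1–6 and 8–16; step 7 makes side-chain bromide 13).

Steps most likely to fail:

1. Step 11 (proposed new method). What may go wrong: protonation and a second reduction of the enal radical anion (net conjugate reduction) or pinacol-type coupling may outrun ring closure, or closure may pass through the chair with the C11 chain axial and lose control of C9. Fallback with known chemistry, setting out from 16: Wittig olefination with [2-(trimethylsilyl)ethylidene]triphenylphosphorane would give the allylsilane F1. TiCl4 in CH2Cl2 at −78 °C would then effect an intramolecular Sakurai conjugate addition of its C9 terminus to C8 of the enone, giving the vinyl decalone F2. Hydroboration of the vinyl group with 9-BBN and NaOH/H2O2 work-up would give the primary alcohol F3, and Dess–Martin oxidation would give keto aldehyde 19, now isolated. The Me2AlCl carbonyl-ene cyclisation of 19 returns to the route at 20.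

2. Step 16. What may go wrong: slow enamine formation at the α-branched aldehyde may let enolisation of the C12 ketone (migration of the C16 alkene into conjugation, allylation at C11) or N-allylation of the amine take over. Fallback, setting out from 23 (C12 still a carbinol, no amine, no palladium): silylation with N,O-bis(trimethylsilyl)acetamide would give the tris(trimethylsilyl) derivative F4. KN(SiMe3)2 in THF at −78 to 0 °C would then close ring D by intramolecular SN2 alkylation of the aldehyde potassium enolate (5-exo-tet), and acidic work-up would give the 12-hydroxy compound F5. Dess–Martin oxidation of F5 returns to the route at 26.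

3. Step 2. What may go wrong: a sluggish cycloaddition of the trisubstituted dienophile, so that thermal loss of CO2 from the adduct or the reversed orientation of the anhydride methyl competes. Fallback, setting out from 3 and purchased 3,5-dibromo-2H-pyran-2-one (BrC1=CC(Br)=COC1=O): site-selective Negishi methylation at the bromide next to the carbonyl would give 5-bromo-3-methyl-2H-pyran-2-one F6, a more reactive ambiphilic diene that should add 3 well below the decarboxylation temperature to give the bromo cycloadduct F7. Pd(PPh3)4 with Bu3SnH (2.5 equiv) would then cleave both the allylic lactone and the vinylic C–Br bond, returning to the route at 6.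

Further compounds
F1 | step 11 | 1,3-dimethyl-2-[(2E)-6-methylhepta-2,5-dienoyl]-3-[(1Z)-3-(trimethylsilyl)prop-1-en-1-yl]cyclohexane-1-carboxylic acid | C[Si](C)(C)C/C=C\[C@]1(C)CCC[C@@](C)(C(=O)O)[C@H]1C(=O)/C=C/CC=C(C)C
F2 | step 11 | 5-ethenyl-1,4a-dimethyl-6-(3-methylbut-2-en-1-yl)-8-oxodecahydronaphthalene-1-carboxylic acid (trans-fused, 5,6-trans) | C=C[C@@H]1[C@@H](CC=C(C)C)CC(=O)[C@H]2[C@@]1(C)CCC[C@@]2(C)C(=O)O
F3 | step 11 | 5-(2-hydroxyethyl)-1,4a-dimethyl-6-(3-methylbut-2-en-1-yl)-8-oxodecahydronaphthalene-1-carboxylic acid | OCC[C@@H]1[C@@H](CC=C(C)C)CC(=O)[C@H]2[C@@]1(C)CCC[C@@]2(C)C(=O)O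
F4 | step 16 | tris(trimethylsilyl) derivative of 23 (C12 silyl ether, C6 and C19 silyl esters) | C=C(CCl)[C@H]1C[C@@H](C=O)[C@@H](C[C@@H]1O[Si](C)(C)C)[C@]1(C)CCC[C@@](C)(C(=O)O[Si](C)(C)C)[C@H]1C(=O)O[Si](C)(C)C
F5 | step 16 | 12-hydroxy-7-oxo-6,7-seco-ent-kaur-16-ene-6,19-dioic acid | C=C1C[C@]2(C=O)C[C@H]1[C@@H](O)C[C@H]2[C@]1(C)CCC[C@@](C)(C(=O)O)[C@H]1C(=O)O
F6 | step 2 | 5-bromo-3-methyl-2H-pyran-2-one | CC1=CC(Br)=COC1=O
F7 | step 2 | racemic 5-bromo analogue of cycloadduct 4 | C[C@]12C=C(Br)[C@H](OC1=O)[C@@](C)(C(=O)OC3=O)[C@H]23
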